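**Retrosynthetic overview**
1. Target 8 is cut at the bond between the ketone carbon and the 3-hydroxyphenyl ring (ring C): an aroyl anion equivalent (the aroyl–palladium made from aldehyde 6 by phenoxide-directed formyl C–H cleavage) plus 3-iodophenol 7, as the last step and without protecting groups.
2. Aldehyde 6 comes from chromene aldehyde 4 by C-prenylation at C8, the only ring carbon still bearing hydrogen.
3. The pyran ring (ring B) of 4 comes from aryl propargyl ether 3 by gold-catalysed 6-endo hydroarylation, which fixes the ring oxygen as the one para to the formyl group.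
4. Ether 3 comes from 2,4,6-trihydroxybenzaldehyde 1 and 3-chloro-3-methylbut-1-yne 2 by selective 4-O-alkylation.
5. Ring order: benzene ring A is bought (1), ring B is closed in step 2, ring C is attached intact in step 4.

Assumption: the target has no stereocentre and no stereogenic double bond, so it is achiral and is made exactly as drawn; no stereocontrol is needed.

**Route**

Step 1
Reactants: 1 2,4,6-trihydroxybenzaldehyde; 2 3-chloro-3-methylbut-1-yne
Product: 3 2,6-dihydroxy-4-[(2-methylbut-3-yn-2-yl)oxy]benzaldehyde
Conditions: DBU (1.05 equiv), CuCl2·2H2O (1 mol %), MeCN, 0 °C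
Reagents that add atoms: 3-chloro-3-methylbut-1-yne (compound 2), C#CC(C)(C)Cl
Why: Copper-catalysed propargylic O-alkylation (Godfrey-type etherification through a copper acetylide); one equivalent of DBU ionises only the most acidic, non-chelated 4-OH para to the formyl group, so the tertiary propargyl unit goes onto that oxygen while the two hydrogen-bonded ortho-OH groups stay free; no stereocentre is formed.

Step 2
Reactants: 3 2,6-dihydroxy-4-[(2-methylbut-3-yn-2-yl)oxy]benzaldehyde
Product: 4 5,7-dihydroxy-2,2-dimethyl-2H-chromene-6-carbaldehyde
Conditions: Ph3PAuNTf2 (2 mol %), CH2Cl2, rt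
Reagents that add atoms: none
Why: Gold-catalysed intramolecular alkyne hydroarylation (6-endo-dig Friedel–Crafts-type cyclisation); cationic monovalent gold activates the terminal alkyne for attack by the ring carbon ortho to the ether oxygen (further activated by one ortho and one para OH; the two ortho carbons are equivalent), and because the aryl–O bond is never broken the pyran oxygen must be the one para to the formyl group; no stereocentre is formed.

Step 3
Reactants: 4 5,7-dihydroxy-2,2-dimethyl-2H-chromene-6-carbaldehyde; 5 1-bromo-3-methylbut-2-ene (prenyl bromide)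
Product: 6 5,7-dihydroxy-2,2-dimethyl-8-(3-methylbut-2-en-1-yl)-2H-chromene-6-carbaldehyde
Conditions: prenyl bromide (1.1 equiv), 10% aq KOH (2.2 equiv), 0 °C to rt
Reagents that add atoms: 1-bromo-3-methylbut-2-ene (compound 5), CC(C)=CCBr
Why: Phenoxide C-alkylation (classical C-prenylation of an acylphloroglucinol in water); C8 is the only ring carbon left with a hydrogen, it is ortho to O1 and the 7-phenoxide and para to the 5-phenoxide, and the protic medium solvates the phenoxide oxygens so the soft allylic bromide is taken up at carbon by SN2 attack to give the linear prenyl group; no stereocentre is formed.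

Step 4
Reactants: 6 5,7-dihydroxy-2,2-dimethyl-8-(3-methylbut-2-en-1-yl)-2H-chromene-6-carbaldehyde; 7 3-iodophenol
Product: 8 (5,7-dihydroxy-2,2-dimethyl-8-(3-methylbut-2-en-1-yl)-2H-chromen-6-yl)(3-hydroxyphenyl)methanone (target)
Conditions: 3-iodophenol (1.2 equiv), PdCl2 (5 mol %), LiCl (20 mol %), Na2CO3 (2.5 equiv), DMF, 100 °C, N2
Reagents that add atoms: 3-iodophenol (compound 7), Oc1cccc(I)c1
Why: Miura-type palladium-catalysed formyl C–H arylation of a salicylaldehyde; 3-iodophenol adds oxidatively to zerovalent palladium, the aryl–palladium binds the 5- or 7-phenoxide of 6 and cleaves the neighbouring aldehyde C–H bond to give an aroyl(aryl)palladium, which acts as an acyl anion equivalent joining the normally electrophilic formyl carbon to the normally electrophilic C–I carbon, and reductive elimination gives the diaryl ketone under weakly basic conditions that spare the acid-sensitive chromene and prenyl groups; no stereocentre is formed.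

**Compound list**
1 | 2,4,6-trihydroxybenzaldehyde | O=Cc1c(O)cc(O)cc1O | starting material
2 | 3-chloro-3-methylbut-1-yne | C#CC(C)(C)Cl | starting material
3 | 2,6-dihydroxy-4-[(2-methylbut-3-yn-2-yl)oxy]benzaldehyde | O=Cc1c(O)cc(OC(C)(C)C#C)cc1O | intermediate
4 | 5,7-dihydroxy-2,2-dimethyl-2H-chromene-6-carbaldehyde | O=Cc1c(O)cc2OC(C)(C)C=Cc2c1O | intermediate
5 | 1-bromo-3-methylbut-2-ene (prenyl bromide) | CC(C)=CCBr | starting material
6 | 5,7-dihydroxy-2,2-dimethyl-8-(3-methylbut-2-en-1-yl)-2H-chromene-6-carbaldehyde | O=Cc1c(O)c(CC=C(C)C)c2OC(C)(C)C=Cc2c1O | intermediate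
7 | 3-iodophenol | Oc1cccc(I)c1 | starting material
8 | (5,7-dihydroxy-2,2-dimethyl-8-(3-methylbut-2-en-1-yl)-2H-chromen-6-yl)(3-hydroxyphenyl)methanone (achiral) | CC(C)=CCc1c(O)c(C(=O)c2cccc(O)c2)c(O)c2c1OC(C)(C)C=C2 | target

**Step count**
Total steps: 4. Longest linear sequence: 4 (1 → 3 → 4 → 6 → 8).

**Three steps most likely to fail**

Step 4 (key coupling). The electron-rich, doubly ortho-substituted aroyl–palladium may lose CO. The aryl–palladium may also undergo Heck addition to the chromene C3=C4 bond. Hot base may open the pyran ring and reclose it onto the 5-oxygen, giving the 8-aroyl-6-prenyl isomer; running at 80 °C is the first adjustment. The fallback sets out from 1 and comes back to the route at 8. It moves the same palladium-mediated formyl C–H arylation to the start, where no alkene or pyran ring is present. Compounds 1 and 7 (PdCl2, LiCl, Na2CO3, DMF, 100 °C) give (3-hydroxyphenyl)(2,4,6-trihydroxyphenyl)methanone F1. Its most acidic 4-OH is alkylated with 2 (DBU, CuCl2·2H2O cat., MeCN, 0 °C) to give [2,6-dihydroxy-4-[(2-methylbut-3-yn-2-yl)oxy]phenyl](3-hydroxyphenyl)methanone F2. Ph3PAuNTf2 in CH2Cl2 closes the pyran ring to give (5,7-dihydroxy-2,2-dimethyl-2H-chromen-6-yl)(3-hydroxyphenyl)methanone F3. C8-prenylation of F3 with 5 in aqueous KOH then gives 8.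

Step 3 (C-prenylation). O-prenylation at the 5- or 7-OH and over-alkylation to a dearomatised gem-diprenyl compound compete, so the yield is likely to be modest. The fallback sets out from 1 and comes back at 6, by-passing 3 and 4. Both prenyl groups are put on the much more C-nucleophilic phloroglucinol core first: 1 with 5 (2.2 equiv, 10% aq KOH, 0 °C) gives 2,4,6-trihydroxy-3,5-bis(3-methylbut-2-en-1-yl)benzaldehyde F4. DDQ (1.0 equiv, benzene, rt to 60 °C) then converts one prenyl group into the 2,2-dimethylpyran ring by dehydrogenative cyclisation through the para oxygen, giving 6. This is a step shorter, but closure onto an ortho oxygen is the expected competitor, so the isomers would have to be separated.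

Step 2 (gold cyclisation). The Lewis-acidic gold catalyst may ionise the tertiary propargylic C–O bond, whose aryloxide is a good leaving group, or be slowed by the chelating hydroxy-aldehyde. The fallback sets out from 1 and comes back at 4, by-passing 3. Compound 1 is condensed directly with 3-methylbut-2-enal (ethylenediammonium diacetate 10 mol %, toluene/DMF, 100 °C, or pyridine, 110 °C) in a Knoevenagel-type C-alkylation, dehydration and oxa-6π electrocyclisation domino. This is one operation instead of two, but it gives up the regiochemical guarantee, because closure onto an ortho oxygen competes and the isomer must be removed by chromatography. It makes no compound beyond those in the list (F0).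

**Further compounds**
F1 | step 4 | (3-hydroxyphenyl)(2,4,6-trihydroxyphenyl)methanone | O=C(c1cccc(O)c1)c1c(O)cc(O)cc1O
F2 | step 4 | [2,6-dihydroxy-4-[(2-methylbut-3-yn-2-yl)oxy]phenyl](3-hydroxyphenyl)methanone | O=C(c1cccc(O)c1)c1c(O)cc(OC(C)(C)C#C)cc1O
F3 | step 4 | (5,7-dihydroxy-2,2-dimethyl-2H-chromen-6-yl)(3-hydroxyphenyl)methanone | O=C(c1cccc(O)c1)c1c(O)cc2OC(C)(C)C=Cc2c1O
F4 | step 3 | 2,4,6-trihydroxy-3,5-bis(3-methylbut-2-en-1-yl)benzaldehyde | O=Cc1c(O)c(CC=C(C)C)c(O)c(CC=C(C)C)c1O
F0 | step 2 | none | none
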